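## Retrosynthetic overview

1. The target comes from one global hydrogenolysis that removes nine benzyl ethers and three blocking bromines.
2. Key disconnection: the diarylmethine bond between C2 of the upper unit and C6 of the lower catechin. It is made while ring C of the upper flavan is opened at C2–O1 by a new boron-templated aryl transfer that sets upper C2 as R.
3. Upper fragment: 6,8-dibromo-tetra-O-benzyl-(+)-catechin 3-O-TMS ether. Lower fragment: 8-bromo-penta-O-benzyl-(+)-catechin-6-yl trifluoroborate.
4. Both fragments come from (+)-catechin through the shared tetra-O-benzyl ether. No ring is built: rings A, B and C of the lower unit and rings A and B of the upper unit are carried from the chiral pool, and ring C of the upper unit is opened in the coupling.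

Assumption: (+)-catechin (commercial, 2R,3S) is an acceptable starting material for both halves; flavan numbering (O1, C2, C3, C4 … C8) is used, and "upper" means the unit whose ring C is opened.

## Route

Step 1
Reactants: 1 (+)-catechin
Product: 2 5,7,3',4'-tetra-O-benzyl-(+)-catechin (2R,3S; 3-OH free)
Conditions: BnBr (4.4 equiv), K2CO3, DMF, 0 °C → rt, Ar
Reagents that add atoms: benzyl bromide, BrCc1ccccc1
Why: Williamson etherification in which carbonate deprotonates only the four phenols, so the secondary alcohol stays free and no stereocentre is touched.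

Step 2
Reactants: 2 5,7,3',4'-tetra-O-benzyl-(+)-catechin
Product: 3 6,8-dibromo-5,7,3',4'-tetra-O-benzyl-(+)-catechin (2R,3S)
Conditions: NBS (2.1 equiv), CH2Cl2, −40 °C → rt
Reagents that add atoms: N-bromosuccinimide, O=C1CCC(=O)N1Br
Why: Electrophilic aromatic bromination of the phloroglucinol-type ring A (far more activated than ring B) at both free positions, which blocks this ring against later Friedel–Crafts attack and makes the O1 aryloxide a better leaving group.

Step 3
Reactants: 3 6,8-dibromo-5,7,3',4'-tetra-O-benzyl-(+)-catechin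
Product: 4 3-O-trimethylsilyl ether of 3 (2R,3S)
Conditions: TMSCl, imidazole, CH2Cl2, 0 °C; filtered, concentrated, used crude
Reagents that add atoms: chlorotrimethylsilane, C[Si](C)(C)Cl
Why: Standard O-silylation of the secondary alcohol, giving a proton-free handle for the later silicon-to-boron exchange.

Step 4
Reactants: 2 5,7,3',4'-tetra-O-benzyl-(+)-catechin
Product: 5 8-bromo-5,7,3',4'-tetra-O-benzyl-(+)-catechin (2R,3S)
Conditions: NBS (1.0 equiv), CH2Cl2, −78 °C → rt
Reagents that add atoms: N-bromosuccinimide, O=C1CCC(=O)N1Br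
Why: Electrophilic aromatic bromination, which on tetra-O-benzyl flavan-3-ols is selective for C8, so bromine blocks C8 and leaves C6 as the only free position of ring A.

Step 5
Reactants: 5 8-bromo-5,7,3',4'-tetra-O-benzyl-(+)-catechin
Product: 6 8-bromo-3,5,7,3',4'-penta-O-benzyl-(+)-catechin (2R,3S)
Conditions: NaH, BnBr, DMF, 0 °C → rt
Reagents that add atoms: benzyl bromide, BrCc1ccccc1
Why: Williamson etherification of the secondary alkoxide, which removes the last acidic proton of the lower unit.

Step 6
Reactants: 6 8-bromo-3,5,7,3',4'-penta-O-benzyl-(+)-catechin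
Product: 7 8-bromo-6-iodo-3,5,7,3',4'-penta-O-benzyl-(+)-catechin (2R,3S)
Conditions: NIS (1.2 equiv), CF3CO2H (10 mol %), MeCN/CH2Cl2, 0 °C → rt, dark
Reagents that add atoms: N-iodosuccinimide, O=C1CCC(=O)N1I
Why: Electrophilic aromatic iodination at C6, the only free position of ring A, which is ortho, ortho and para to three oxygens and therefore more reactive than any position of ring B.

Step 7
Reactants: 7 8-bromo-6-iodo-3,5,7,3',4'-penta-O-benzyl-(+)-catechin
Product: 10 potassium (8-bromo-penta-O-benzylcatechin-6-yl)trifluoroborate, via arylmagnesium chloride 8 (not isolated), via dimethyl boronate 9 (not isolated)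
Conditions: iPrMgCl·LiCl (1.1 equiv), THF, −40 °C; B(OMe)3, −40 °C → rt; aq. KHF2, MeOH, 0 °C → rt
Reagents that add atoms: trimethyl borate, COB(OC)OC; potassium hydrogen difluoride, F.[F-].[K+]
Why: Iodine–magnesium exchange (fast for an iodide flanked by two alkoxy groups, while the bromide is inert at −40 °C), followed by electrophilic borylation and conversion of the boronate into the storable trifluoroborate.

Step 8
Reactants: 4 3-O-trimethylsilyl ether of 6,8-dibromo-tetra-O-benzyl-(+)-catechin; 10 potassium (8-bromo-penta-O-benzylcatechin-6-yl)trifluoroborate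
Product: 14 tribromo nona-O-benzyl ether of the target (new diarylmethine centre R; ring C of the upper unit opened), via aryldifluoroborane 11 (not isolated), via fluoroboryl ether 12 (not isolated), via cyclic fluoroborate 13 (not isolated)
Conditions: 10 (1.3 equiv), TMSOTf (1.5 equiv), 2,6-di-tert-butyl-4-methylpyridine (0.3 equiv), 4 Å molecular sieves, CH2Cl2, −78 °C, 20 min; then 4, −78 → −20 °C; then aq. NaHCO3
Reagents that add atoms: none
Why: Proposed new method: a hydroxyl-tethered, boron-templated arylative opening of the flavan C2–O1 bond, in which TMSOTf strips one fluoride from 10 to give aryldifluoroborane 11, silicon-to-boron exchange with the O-TMS group of 4 gives the O3-bound aryl(fluoro)borane 12, its boron chelates O1 in the 2,3-diaxial half-chair so that the benzylic C2–O1 bond ionises to a 3,4-dialkoxybenzyl cation while boron becomes a tetracoordinate borate, and this ate complex transfers its electron-rich aryl group ipso to C2 through a five-membered transition state on the O3 face of the rotamer that keeps C3–H eclipsed with the cation plane (1,3-allylic strain), which sets C2 as R (net inversion relative to catechin, anti in the Petasis sense) and fixes the linkage at C6 because boron marks that carbon; the closest known reaction types are the Petasis borono-Mannich reaction of α-hydroxy aldehydes (hydroxyl-directed anti-selective aryl transfer from a boronate) and Lewis-acid-promoted additions of organotrifluoroborates to oxocarbenium and benzylic cations, neither of which has been used to open a cyclic benzylic aryl ether or to set a diarylmethine centre in this way.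

Step 9
Reactants: 14 tribromo nona-O-benzyl ether of the target
Product: 15 the target gambiriin (all phenols and both alcohols free; chain 1R,2S; flavan 2R,3S)
Conditions: H2 (1 atm), Pd(OH)2/C, Et3N, THF/MeOH/H2O, rt; filtration under Ar, reversed-phase chromatography, lyophilisation
Reagents that add atoms: none
Why: Heterogeneous hydrogenolysis cleaves the nine benzyl ethers and hydrodebrominates the three aryl bromides (Et3N takes up HBr) without touching any stereocentre, the flavan C2–O1 bond or the diarylmethine C–C bond.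

## Compound list

1 | (+)-catechin, (2R,3S)-2-(3,4-dihydroxyphenyl)chromane-3,5,7-triol | O[C@H]1Cc2c(O)cc(O)cc2O[C@@H]1c1ccc(O)c(O)c1 | starting material

2 | 5,7,3',4'-tetra-O-benzyl-(+)-catechin, (2R,3S)-5,7-bis(benzyloxy)-2-[3,4-bis(benzyloxy)phenyl]chroman-3-ol | O[C@H]1Cc2c(OCc3ccccc3)cc(OCc3ccccc3)cc2O[C@@H]1c1ccc(OCc2ccccc2)c(OCc2ccccc2)c1 | intermediate

3 | (2R,3S)-6,8-dibromo-5,7-bis(benzyloxy)-2-[3,4-bis(benzyloxy)phenyl]chroman-3-ol | O[C@H]1Cc2c(OCc3ccccc3)c(Br)c(OCc3ccccc3)c(Br)c2O[C@@H]1c1ccc(OCc2ccccc2)c(OCc2ccccc2)c1 | intermediate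

4 | 3-O-trimethylsilyl ether of 3 (2R,3S) | C[Si](C)(C)O[C@H]1Cc2c(OCc3ccccc3)c(Br)c(OCc3ccccc3)c(Br)c2O[C@@H]1c1ccc(OCc2ccccc2)c(OCc2ccccc2)c1 | intermediate

5 | (2R,3S)-8-bromo-5,7-bis(benzyloxy)-2-[3,4-bis(benzyloxy)phenyl]chroman-3-ol | O[C@H]1Cc2c(OCc3ccccc3)cc(OCc3ccccc3)c(Br)c2O[C@@H]1c1ccc(OCc2ccccc2)c(OCc2ccccc2)c1 | intermediate

6 | (2R,3S)-8-bromo-3,5,7-tris(benzyloxy)-2-[3,4-bis(benzyloxy)phenyl]chromane | C(c1ccccc1)O[C@H]1Cc2c(OCc3ccccc3)cc(OCc3ccccc3)c(Br)c2O[C@@H]1c1ccc(OCc2ccccc2)c(OCc2ccccc2)c1 | intermediate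

7 | (2R,3S)-8-bromo-6-iodo-3,5,7-tris(benzyloxy)-2-[3,4-bis(benzyloxy)phenyl]chromane | C(c1ccccc1)O[C@H]1Cc2c(OCc3ccccc3)c(I)c(OCc3ccccc3)c(Br)c2O[C@@H]1c1ccc(OCc2ccccc2)c(OCc2ccccc2)c1 | intermediate

8 | 6-chloromagnesio derivative of 6 (arylmagnesium chloride, LiCl complex; 2R,3S) | C(c1ccccc1)O[C@H]1Cc2c(OCc3ccccc3)c([Mg]Cl)c(OCc3ccccc3)c(Br)c2O[C@@H]1c1ccc(OCc2ccccc2)c(OCc2ccccc2)c1 | intermediate

9 | dimethyl [(2R,3S)-8-bromo-penta-O-benzylcatechin-6-yl]boronate | C(c1ccccc1)O[C@H]1Cc2c(OCc3ccccc3)c(B(OC)OC)c(OCc3ccccc3)c(Br)c2O[C@@H]1c1ccc(OCc2ccccc2)c(OCc2ccccc2)c1 | intermediate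

10 | potassium [(2R,3S)-8-bromo-3,5,7-tris(benzyloxy)-2-(3,4-bis(benzyloxy)phenyl)chroman-6-yl]trifluoroborate | [K+].C(c1ccccc1)O[C@H]1Cc2c(OCc3ccccc3)c([B-](F)(F)F)c(OCc3ccccc3)c(Br)c2O[C@@H]1c1ccc(OCc2ccccc2)c(OCc2ccccc2)c1 | intermediate

11 | [(2R,3S)-8-bromo-penta-O-benzylcatechin-6-yl]difluoroborane | C(c1ccccc1)O[C@H]1Cc2c(OCc3ccccc3)c(B(F)F)c(OCc3ccccc3)c(Br)c2O[C@@H]1c1ccc(OCc2ccccc2)c(OCc2ccccc2)c1 | intermediate

12 | O3-[aryl(fluoro)boryl] ether: the 3-oxygen of 3 bound to B(F) that carries the lower catechin-6-yl group (all flavan centres 2R,3S) | FB(c1c(OCc2ccccc2)c(Br)c2c(c1OCc1ccccc1)C[C@H](OCc1ccccc1)[C@@H](c1ccc(OCc3ccccc3)c(OCc3ccccc3)c1)O2)O[C@H]1Cc2c(OCc3ccccc3)c(Br)c(OCc3ccccc3)c(Br)c2O[C@@H]1c1ccc(OCc2ccccc2)c(OCc2ccccc2)c1 | intermediate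

13 | seven-membered cyclic fluoroborate of 14: B(F) bridges the carbinol oxygen and the ring A phenol oxygen; chain 1R,2S; lower flavan 2R,3S | c1ccccc1COc1c(Br)c(OCc2ccccc2)c(C[C@H](O%10)[C@H](c2ccc(OCc3ccccc3)c(OCc3ccccc3)c2)c2c(OCc3ccccc3)c(Br)c3c(c2OCc2ccccc2)C[C@H](OCc2ccccc2)[C@@H](c2ccc(OCc4ccccc4)c(OCc4ccccc4)c2)O3)c(OB%10F)c1Br | intermediate

14 | tribromo nona-O-benzyl ether of the target, (1R,2S)-1-[3,4-bis(benzyloxy)phenyl]-1-[(2R,3S)-8-bromo-3,5,7-tris(benzyloxy)-2-(3,4-bis(benzyloxy)phenyl)chroman-6-yl]-3-[4,6-bis(benzyloxy)-3,5-dibromo-2-hydroxyphenyl]propan-2-ol | c1ccccc1COc1c(Br)c(OCc2ccccc2)c(C[C@H](O)[C@H](c2ccc(OCc3ccccc3)c(OCc3ccccc3)c2)c2c(OCc3ccccc3)c(Br)c3c(c2OCc2ccccc2)C[C@H](OCc2ccccc2)[C@@H](c2ccc(OCc4ccccc4)c(OCc4ccccc4)c2)O3)c(O)c1Br | intermediate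

15 | the target gambiriin, (2R,3S)-2-(3,4-dihydroxyphenyl)-6-[(1R,2S)-1-(3,4-dihydroxyphenyl)-2-hydroxy-3-(2,4,6-trihydroxyphenyl)propyl]chromane-3,5,7-triol | Oc1cc(O)c(C[C@H](O)[C@H](c2ccc(O)c(O)c2)c2c(O)cc3c(c2O)C[C@H](O)[C@@H](c2ccc(O)c(O)c2)O3)c(O)c1 | target

## Step count and risks

Total steps: 9. Longest linear sequence: 7 (steps 1, 4, 5, 6, 7, 8, 9). The upper branch is 3 steps (1, 2, 3) before the coupling.

Stereochemistry: lower C2 (R), lower C3 (S) and the carbinol (S) come unchanged from (+)-catechin. The diarylmethine centre (R) is set in step 8; the original C2 configuration of the upper unit is erased on ionisation and does not matter.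

The three steps most likely to fail:

1. Step 7 (borylation of the di-ortho-alkoxy aryl iodide). The risks are competing bromine–magnesium exchange or benzylic deprotonation, and sluggish trapping at the hindered carbon. Fallback: setting out from 7, a Miyaura borylation (B2pin2, PdCl2(dppf), KOAc, dioxane, 80 °C) is used, in which zerovalent palladium inserts into the carbon–iodine bond far faster than into the hindered carbon–bromine bond. It gives the 6-pinacolboronate of 6 F1, which aqueous potassium hydrogen difluoride in MeOH converts into the trifluoroborate. The fallback comes back to the route at 10.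

2. Step 8 (the proposed new reaction). The risks are:
   - ionisation may be too slow with only the tethered boron as Lewis acid;
   - a 1,2-hydride shift from the neighbouring carbinol carbon in the cation would give a 1,3-diarylpropan-2-one;
   - the very electron-rich aryl–boron bond may protodeboronate;
   - ring C of the lower unit may ionise competitively, although it has no tethered boron and a poorer aryloxide leaving group.

   Fallback with known chemistry: setting out from 3 and 6 (2 equiv), boron trifluoride etherate in CH2Cl2/hexafluoroisopropanol at −20 → 0 °C effects a Lewis-acid Friedel–Crafts alkylation. The benzylic carbon–oxygen bond of ring C of 3 ionises to the p-alkoxybenzyl cation and is captured by the only free position of ring A of 6 (position 6, with position 8 blocked by bromine, the established blocking tactic for 6-linked flavan dimers). The diarylmethine centre is then under substrate control only, so the product is obtained together with the epimer of 14 at the diarylmethine carbon F2, which is removed by preparative HPLC. The fallback comes back to the route at 14.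

3. Step 9 (twelve hydrogenolytic events in one pot). The risks are incomplete debromination, HBr-poisoned catalyst, and air oxidation of the free catechols during a long reaction. Fallback: setting out from 14, the three bromines are first removed by radical hydrodebromination (Bu3SnH, AIBN, toluene, 100 °C), giving the bromine-free nona-O-benzyl ether F3, which is purified on silica. A short hydrogenolysis of the benzyl ethers alone (dihydrogen over Pd(OH)2/C, THF/MeOH) then comes back to the route at 15.

## Further compounds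

F1 | step 7 | 2-[(2R,3S)-8-bromo-penta-O-benzylcatechin-6-yl]-4,4,5,5-tetramethyl-1,3,2-dioxaborolane | C(c1ccccc1)O[C@H]1Cc2c(OCc3ccccc3)c(B4OC(C)(C)C(C)(C)O4)c(OCc3ccccc3)c(Br)c2O[C@@H]1c1ccc(OCc2ccccc2)c(OCc2ccccc2)c1

F2 | step 8 | (1S,2S) epimer of 14 at the diarylmethine carbon | c1ccccc1COc1c(Br)c(OCc2ccccc2)c(C[C@H](O)[C@@H](c2ccc(OCc3ccccc3)c(OCc3ccccc3)c2)c2c(OCc3ccccc3)c(Br)c3c(c2OCc2ccccc2)C[C@H](OCc2ccccc2)[C@@H](c2ccc(OCc4ccccc4)c(OCc4ccccc4)c2)O3)c(O)c1Br

F3 | step 9 | bromine-free nona-O-benzyl ether of the target (1R,2S chain; lower flavan 2R,3S) | c1ccccc1COc1cc(OCc2ccccc2)c(C[C@H](O)[C@H](c2ccc(OCc3ccccc3)c(OCc3ccccc3)c2)c2c(OCc3ccccc3)cc3c(c2OCc2ccccc2)C[C@H](OCc2ccccc2)[C@@H](c2ccc(OCc4ccccc4)c(OCc4ccccc4)c2)O3)c(O)c1
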